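## The problem

The target is a resveratrol-type trimer in which two trans-2,3-diaryl-2,3-dihydrobenzofurans share one benzene ring. Ring B is the C3 aryl group of the first dihydrofuran (through B1) and also the benzo ring of the second (O1′ on B4, C3′ on B5), with a free hydroxyl on B3. The first dihydrofuran is fused to ring A, which carries a hydroxyl at C6 and a (Z)-4-hydroxystyryl arm at C4, directly beside ring B. There are four stereocentres in two pairs, (2S,3S) and (2′R,3′R). Within a pair the trans arrangement is the stable one, so one centre can set or correct its neighbour, but the pairs are separated by the flat ring B and no relay between them can be counted on. The seven phenols are easily oxidised. The Z-stilbene isomerises under acid, light or radical conditions and, once protonated, invites Friedel–Crafts closure onto ring B. Both benzylic C–O bonds (C2–O1, C2′–O1′) can ionise because each carbon carries a para-oxygenated aryl group. The enabling feature is the pattern on ring B: an ether oxygen on B4 flanked by a hydroxyl on B3 and by C3′ on B5 is what results when the alkene carbon of a 4-hydroxystilbene radical couples to the free ortho position of a 2-alkoxyphenol and the phenol closes onto the quinone methide, and the aryl groups on C3′ and C2′ sit where that coupling puts them.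

## Retrosynthesis

**Z-alkene last (20 to 19).** No skeletal bond is cut; the two alkene hydrogens of 20 are removed to give diarylalkyne 19. Carrying the Z-stilbene itself would expose it to the oxidant of the ring-forming step and to the Lewis acid of the deprotection, where a protonated styrene beside ring B isomerises or cyclises. An alkyne does neither, and it is installed by a coupling that needs no control of geometry. The forward step must stop at the cis-alkene and leave both cyclic benzylic ethers alone.

**Phenols unmasked (19 to 18).** Six O–methyl bonds are cut. Methyl ethers are kept because the commercial partners 13 and 16 bring four of them and because they survive every reagent of the route. The cost is a Lewis-acidic penultimate step, which is acceptable only because no alkene is present yet. The trans rings are safe in a thermodynamic sense: C3 and C3′ cannot epimerise, so a benzylic C–O bond that opens should re-close trans.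

**Ring-B dihydrofuran (18 to 15 and 16).** The bonds C3′–B5 and O1′–C2′ are cut together, which opens the second dihydrofuran and removes two stereocentres and about a third of the skeleton in one move. Phenol 15 holds the whole ring-A half, and pterostilbene 16 is bought. Building this ring stepwise on ring B before the halves are joined would cost several steps and its own asymmetric method. The forward reaction is a one-electron oxidation of both phenols, C–C coupling, and closure of the ring-B phenol onto quinone methide 17. It has to favour cross- over homo-coupling and carbon over oxygen coupling. It cannot be expected to choose a face at C3′, so 18 has to be separated from its (2′S,3′S) diastereomer.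

**Alkyne arm (15 to 14, then 12 and 13).** The C4–C(sp) bond is cut, leading to aryl triflate 12 and 4-ethynylanisole 13. The triflate comes from phenol 11, itself from benzyl ether 10. The arm is attached after the nickel step because neither a triflate nor an alkyne is safe under zerovalent nickel and an arylzinc reagent. Removal of the silyl group from 14 then frees the one phenol (B4–OH) that the key step needs.

**Ring B onto C3 (10 to 6 and 8).** The C3–B1 bond is cut. Redox-active ester 6 becomes a planar C3 radical on decarboxylation, and arylzinc reagent 9, made from silyl ether 8 of 4-bromo-2-methoxyphenol 7, delivers ring B. This is preferred to an ionic arylation at C3, since a C3 cation would lose the C2 hydrogen and aromatise to a benzofuran. The forward step must deliver the aryl group trans to the C2 aryl group, so C2 controls C3. The configuration of C3 in acid 5 and ester 4 is therefore of no consequence.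

**Ring-A dihydrofuran from the chiral pool (4 to 3, 2 and 1).** The C3–C3a bond is cut: ester 4 is the ring-contracted form of flavanone 3, in which ring-A carbon C4a has moved from the carbonyl carbon to C3. Flavanone 3 is (S)-naringenin 1 with its two free phenols methylated (2) and its chelated 5-hydroxyl benzylated. The benzyl group later becomes the handle for the arm. C2 comes from 1 unchanged, so each protection step must avoid opening the pyranone to the chalcone.

## Roads not taken

**Alternative 1:** The C2–aryl and C3–ring B bonds of the first dihydrofuran are cut at once, with the ring left open. In the forward sense, 4-methoxyphenyllithium A4 adds to the ring-A alkenyl boronate A2, and the boron ate complex couples with ring-B aryl bromide A3 under a palladium catalyst with a chiral ferrocenyl bisphosphine. This gives the anti triarylethyl boronate A1 by 1,2-migration and reductive elimination. Its merits are real. Both ring-A stereocentres are set by the catalyst in one step, with no reliance on a natural product of uncertain optical purity. Bromide A3 enters with its own stereocentres fixed, so no late diastereomer mixture arises, and in this respect it is better than the chosen plan. Its weak points for this target are these: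
- the alkene of A2 carries an aryl group with two ortho substituents, a hindered case for the migration;
- three further operations (C–B oxidation, acetal removal, ring closure at a cation-prone benzylic carbon) are needed before the dihydrofuran exists;
- A3 must first be made as a single enantiomer, which returns to the unsolved problem of the ring-B dihydrofuran.

The chosen plan sets against it a shorter route, a chiral-pool C2, and formation of the second dihydrofuran in one step from a commercial stilbene.

**Alternative 2:** The C3–C3a bond is cut and the ring contraction of flavanone 3 to ester A5 (the same compound as 4) is taken as the strategic step. A trivalent iodine oxidant in an orthoformate moves ring-A carbon C4a from C4 to C3. The step is cheap, starts from the chiral pool and fixes the trans ring. The chosen plan uses it unchanged as its step 3, so up to that point the two roads coincide and this one is equally good. As a strategy it stops too early. It delivers an ester where ring B should be and says nothing about how ring B, its dihydrofuran and the two remaining stereocentres arrive. If that ring were then built stepwise with a stereocontrolled method, the diastereomer loss of the chosen plan would be avoided, at the cost of several more steps. The chosen plan closes the gap with one decarboxylative arylation and one oxidative coupling.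

**Alternative 3:** The C3–C3a and O1–C2 bonds are cut, so that the ring-A dihydrofuran comes from quinone ester A7 and E-stilbene A8 in an asymmetric [3+2] reaction under a chiral copper bisoxazoline Lewis acid, giving A6. Both ring-A stereocentres come from the catalyst, C4 emerges already bearing a carbon substituent (no triflate needed), and ring B carries a bromine and a protected phenol for later use. In enantiocontrol and in independence from a base-sensitive flavanone it is better than the chosen plan. Against it for this target:
- A6 has a C5 hydroxyl that the target lacks and that must be removed reductively;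
- the ester must be turned into the Z-styryl arm by reduction and olefination with uncertain geometry;
- the stilbene has an electron-poor ring B and is a sluggish partner;
- the second dihydrofuran still has to be built from the aryl bromide with its own stereochemical problem.

The chosen plan is shorter, needs no redox corrections on ring A, and makes the ring-B dihydrofuran directly.

Key step: step 12

Remark: unprimed locants refer to the dihydrobenzofuran fused to ring A, primed locants to the one fused to ring B, and B1–B6 to ring B (B1 bonded to C3); commercial 1 is assumed to be enantiomerically pure, and it and intermediates 3 to 5 are to be checked by chiral HPLC.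

## Route

Step 1
Reactants: 1 (S)-naringenin
Product: 2 (2S)-5-hydroxy-7-methoxy-2-(4-methoxyphenyl)chroman-4-one
Conditions: MeOH, PPh3, DIAD, THF, 0 °C to rt
Reagents that add atoms: methanol, CO
Why: Mitsunobu etherification of the two acidic phenols (C7 and C4′); the 5-hydroxyl, hydrogen-bonded to the C4 carbonyl, should stay free, and the near-neutral medium avoids the base-induced retro-oxa-Michael ring opening that would racemise C2.

Step 2
Reactants: 2 (2S)-5-hydroxy-7-methoxy-2-(4-methoxyphenyl)chroman-4-one
Product: 3 (2S)-5-(benzyloxy)-7-methoxy-2-(4-methoxyphenyl)chroman-4-one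
Conditions: BnBr, Ag2O, DMF, rt, dark
Reagents that add atoms: benzyl bromide, BrCc1ccccc1
Why: Purdie-type O-alkylation; the silver oxide serves as a mild heterogeneous base and halide acceptor, so the chelated phenol should be benzylated without a soluble strong base that could enolise C3 and open the ring.

Step 3
Reactants: 3 (2S)-5-(benzyloxy)-7-methoxy-2-(4-methoxyphenyl)chroman-4-one
Product: 4 methyl (2S,3S)-4-(benzyloxy)-6-methoxy-2-(4-methoxyphenyl)-2,3-dihydro-1-benzofuran-3-carboxylate
Conditions: PhI(OAc)2, H2SO4 (cat.), HC(OMe)3, rt; aq. NaHCO3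
Reagents that add atoms: trimethyl orthoformate, COC(OC)OC; water, O
Why: Oxidative ring contraction of a flavanone by trivalent iodine (1,2-aryl shift): the orthoformate turns the ketone into its enol ether, the iodane adds at C3 anti to the C2 aryl group, and loss of iodobenzene is assisted by migration of the electron-rich ring-A carbon C4a from the ketal carbon to C3, the resulting dimethoxycarbenium ion ending as the methyl ester. C2 is not touched and the ester lies trans to the C2 aryl group, the stable arrangement; the C3 configuration is erased again in step 7.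

Step 4
Reactants: 4 methyl (2S,3S)-4-(benzyloxy)-6-methoxy-2-(4-methoxyphenyl)-2,3-dihydro-1-benzofuran-3-carboxylate
Product: 5 (2S,3S)-4-(benzyloxy)-6-methoxy-2-(4-methoxyphenyl)-2,3-dihydro-1-benzofuran-3-carboxylic acid
Conditions: LiOH·H2O, THF/MeOH/H2O, rt to 40 °C; then 1 M HCl
Reagents that add atoms: lithium hydroxide, [Li+].[OH-]
Why: Ester saponification; expulsion of the ring phenoxide from the ester enolate would be a disfavoured 5-endo process, so C2 should be retained, and any equilibration at C3 leads to the trans acid.

Step 5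
Reactants: 5 (2S,3S)-4-(benzyloxy)-6-methoxy-2-(4-methoxyphenyl)-2,3-dihydro-1-benzofuran-3-carboxylic acid
Product: 6 1,3-dioxoisoindolin-2-yl (2S,3S)-4-(benzyloxy)-6-methoxy-2-(4-methoxyphenyl)-2,3-dihydro-1-benzofuran-3-carboxylate
Conditions: N-hydroxyphthalimide, DIC, DMAP (cat.), CH2Cl2, rt
Reagents that add atoms: N-hydroxyphthalimide, O=C1c2ccccc2C(=O)N1O
Why: Carbodiimide esterification to the redox-active N-acyloxyphthalimide; neutral conditions, no stereocentre involved.

Step 6
Reactants: 7 4-bromo-2-methoxyphenol
Product: 8 (4-bromo-2-methoxyphenoxy)triisopropylsilane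
Conditions: TIPSCl, imidazole, DMF, rt
Reagents that add atoms: chlorotriisopropylsilane, CC(C)[Si](Cl)(C(C)C)C(C)C
Why: Standard silylation of a phenol; the bulky silyl ether tolerates bromine–lithium exchange para to it and is later removed by fluoride without touching methyl ethers.

Step 7
Reactants: 6 1,3-dioxoisoindolin-2-yl (2S,3S)-4-(benzyloxy)-6-methoxy-2-(4-methoxyphenyl)-2,3-dihydro-1-benzofuran-3-carboxylate; 8 (4-bromo-2-methoxyphenoxy)triisopropylsilane
Product: 10 (2S,3S)-4-(benzyloxy)-6-methoxy-3-[3-methoxy-4-(triisopropylsilyloxy)phenyl]-2-(4-methoxyphenyl)-2,3-dihydro-1-benzofuran, via arylzinc chloride 9 (not isolated)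
Conditions: 8 (3 equiv), n-BuLi, THF, −78 °C; ZnCl2, −78 °C to rt; then 6, NiCl2(dme) (20 mol%), 4,4′-di-tert-butyl-2,2′-bipyridine (40 mol%), THF/DMF, rt
Reagents that add atoms: none
Why: Nickel-catalysed decarboxylative Negishi arylation of a redox-active ester: electron transfer to 6 releases CO2 and phthalimide and leaves a planar benzylic C3 radical, which is captured by the aryl–nickel species and released by reductive elimination. The aryl group should arrive on the face opposite the C2 aryl group, so C2 sets C3 trans (3S); the benzyl ether is inert to low-valent nickel at room temperature.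

Step 8
Reactants: 10 (2S,3S)-4-(benzyloxy)-6-methoxy-3-[3-methoxy-4-(triisopropylsilyloxy)phenyl]-2-(4-methoxyphenyl)-2,3-dihydro-1-benzofuran
Product: 11 (2S,3S)-6-methoxy-3-[3-methoxy-4-(triisopropylsilyloxy)phenyl]-2-(4-methoxyphenyl)-2,3-dihydro-1-benzofuran-4-ol
Conditions: H2 (1 atm), Pd/C (10 wt%), EtOAc, rt
Reagents that add atoms: none
Why: Hydrogenolysis of an aryl benzyl ether; the cyclic benzylic C2–O bond is cleaved far more slowly than an O-benzyl group, and no alkene or alkyne is present yet.

Step 9
Reactants: 11 (2S,3S)-6-methoxy-3-[3-methoxy-4-(triisopropylsilyloxy)phenyl]-2-(4-methoxyphenyl)-2,3-dihydro-1-benzofuran-4-ol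
Product: 12 (2S,3S)-6-methoxy-3-[3-methoxy-4-(triisopropylsilyloxy)phenyl]-2-(4-methoxyphenyl)-2,3-dihydro-1-benzofuran-4-yl trifluoromethanesulfonate
Conditions: Tf2O, pyridine, CH2Cl2, 0 °C
Reagents that add atoms: trifluoromethanesulfonic anhydride, O=S(=O)(OS(=O)(=O)C(F)(F)F)C(F)(F)F
Why: Triflation of the only free hydroxyl; this turns the former naringenin 5-oxygen into a leaving group for C–C coupling.

Step 10
Reactants: 12 (2S,3S)-6-methoxy-3-[3-methoxy-4-(triisopropylsilyloxy)phenyl]-2-(4-methoxyphenyl)-2,3-dihydro-1-benzofuran-4-yl trifluoromethanesulfonate; 13 1-ethynyl-4-methoxybenzene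
Product: 14 triisopropyl{2-methoxy-4-[(2S,3S)-6-methoxy-2-(4-methoxyphenyl)-4-[(4-methoxyphenyl)ethynyl]-2,3-dihydro-1-benzofuran-3-yl]phenoxy}silane
Conditions: PdCl2(PPh3)2 (5 mol%), CuI (10 mol%), Et3N, DMF, 70 °C
Reagents that add atoms: none
Why: Sonogashira coupling of an aryl triflate with a terminal alkyne forms the C4–C(sp) bond; no geometry has to be controlled and the stereocentres are remote from the reacting carbon.

Step 11
Reactants: 14 triisopropyl{2-methoxy-4-[(2S,3S)-6-methoxy-2-(4-methoxyphenyl)-4-[(4-methoxyphenyl)ethynyl]-2,3-dihydro-1-benzofuran-3-yl]phenoxy}silane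
Product: 15 2-methoxy-4-[(2S,3S)-6-methoxy-2-(4-methoxyphenyl)-4-[(4-methoxyphenyl)ethynyl]-2,3-dihydro-1-benzofuran-3-yl]phenol
Conditions: TBAF, AcOH, THF, 0 °C
Reagents that add atoms: none
Why: Fluoride cleavage of the aryl silyl ether frees the single phenol (B4–OH) needed for the coupling; buffering with acetic acid keeps the phenoxide from standing in basic solution.

Step 12
Reactants: 15 2-methoxy-4-[(2S,3S)-6-methoxy-2-(4-methoxyphenyl)-4-[(4-methoxyphenyl)ethynyl]-2,3-dihydro-1-benzofuran-3-yl]phenol; 16 pterostilbene, 4-[(E)-2-(3,5-dimethoxyphenyl)ethenyl]phenol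
Product: 18 4-[(2R,3R)-3-(3,5-dimethoxyphenyl)-7-methoxy-5-[(2S,3S)-6-methoxy-2-(4-methoxyphenyl)-4-[(4-methoxyphenyl)ethynyl]-2,3-dihydro-1-benzofuran-3-yl]-2,3-dihydro-1-benzofuran-2-yl]phenol, via quinone methide 17 (not isolated)
Conditions: Ag2O (3 equiv), 16 (1 equiv at the start, 2 equiv more by syringe pump over 6 h), toluene/acetone 2:1, 4 Å sieves, rt, dark, Ar; then preparative HPLC
Reagents that add atoms: none
Why: Ag2O oxidises both phenols by one electron; the radical of 16 carries spin on the alkene carbon next to the dimethoxyphenyl ring, and the guaiacyl radical of 15 carries it on B5. Radical–radical coupling forms C3′–B5; tautomerisation restores the ring-B phenol (17), and the B4 hydroxyl adds to the quinone methide carbon in a 5-exo-trig oxa-Michael closure, forming O1′–C2′. The closest known reaction type is the Ag2O dehydrodimerisation of 4-hydroxystilbenes and propenylphenols to trans-phenylcoumarans, together with the end-wise cross-coupling of such radicals onto guaiacyl units that bear a saturated para substituent. C2′ is set in the ring closure and should come out trans to the C3′ aryl group, since the phenol adds anti to that group and the closure can revert through 17. C3′ is set in the radical coupling; the nearest stereocentre (C3) lies across ring B, so neither face is favoured, and 18 and its (2′S,3′S) diastereomer should both form and are separated by HPLC. Cross- over homo-coupling is served by keeping 15 limiting and feeding 16 in excess, with some 16 present from the start so that the radical of 15 meets a stilbene radical before it can lose the doubly benzylic C3 hydrogen. Carbon over oxygen coupling is served by the dry, non-nucleophilic medium: an O-linked quinone methide finds no trap and its weak C–O bond can revert, whereas the C-linked adduct is drained by rearomatisation and ring closure. The site is fixed by the substrate: B3 carries methoxy, B1 carries C3, the ring-B phenol has no conjugated side chain and can act only as ring donor, all other oxygens are methyl ethers, and the diarylalkyne is inert.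

Step 13
Reactants: 18 4-[(2R,3R)-3-(3,5-dimethoxyphenyl)-7-methoxy-5-[(2S,3S)-6-methoxy-2-(4-methoxyphenyl)-4-[(4-methoxyphenyl)ethynyl]-2,3-dihydro-1-benzofuran-3-yl]-2,3-dihydro-1-benzofuran-2-yl]phenol
Product: 19 (2S,3S)-3-[(2R,3R)-3-(3,5-dihydroxyphenyl)-7-hydroxy-2-(4-hydroxyphenyl)-2,3-dihydro-1-benzofuran-5-yl]-2-(4-hydroxyphenyl)-4-[(4-hydroxyphenyl)ethynyl]-2,3-dihydro-1-benzofuran-6-ol
Conditions: BBr3 (14 equiv), CH2Cl2, −78 to 0 °C; MeOH, then aq. NaHCO3
Reagents that add atoms: none
Why: Lewis-acid cleavage of the six aryl methyl ethers by BBr3; with an alkyne in place of the Z-alkene there is no styrene to protonate, so acid-induced isomerisation and Friedel–Crafts closure onto ring B are excluded, and a benzylic C–O bond that opens should re-close trans because C3 and C3′ cannot epimerise.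

Step 14
Reactants: 19 (2S,3S)-3-[(2R,3R)-3-(3,5-dihydroxyphenyl)-7-hydroxy-2-(4-hydroxyphenyl)-2,3-dihydro-1-benzofuran-5-yl]-2-(4-hydroxyphenyl)-4-[(4-hydroxyphenyl)ethynyl]-2,3-dihydro-1-benzofuran-6-ol
Product: 20 (2S,3S)-3-[(2R,3R)-3-(3,5-dihydroxyphenyl)-7-hydroxy-2-(4-hydroxyphenyl)-2,3-dihydro-1-benzofuran-5-yl]-2-(4-hydroxyphenyl)-4-[(Z)-2-(4-hydroxyphenyl)ethenyl]-2,3-dihydro-1-benzofuran-6-ol (CNP0172909.2)
Conditions: H2 (1 atm), Pd/CaCO3 poisoned with Pb(OAc)2 (Lindlar catalyst), quinoline, EtOAc/MeOH, rt, dark
Reagents that add atoms: none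
Why: Lindlar semi-hydrogenation; syn delivery of hydrogen to the diarylalkyne on the poisoned palladium surface gives the Z-alkene, quinoline and monitoring of hydrogen uptake guard against over-reduction, and the molecule has no other reducible group.

## Compound list

1 | (S)-naringenin, (2S)-5,7-dihydroxy-2-(4-hydroxyphenyl)chroman-4-one | O=C1C[C@@H](c2ccc(O)cc2)Oc2cc(O)cc(O)c12 | starting material
2 | (2S)-5-hydroxy-7-methoxy-2-(4-methoxyphenyl)chroman-4-one | O=C1C[C@@H](c2ccc(OC)cc2)Oc2cc(OC)cc(O)c12 | intermediate
3 | (2S)-5-(benzyloxy)-7-methoxy-2-(4-methoxyphenyl)chroman-4-one | O=C1C[C@@H](c2ccc(OC)cc2)Oc2cc(OC)cc(OCc3ccccc3)c12 | intermediate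
4 | methyl (2S,3S)-4-(benzyloxy)-6-methoxy-2-(4-methoxyphenyl)-2,3-dihydro-1-benzofuran-3-carboxylate | O(Cc1ccccc1)c1cc(OC)cc2c1[C@H](C(=O)OC)[C@@H](c1ccc(OC)cc1)O2 | intermediate
5 | (2S,3S)-4-(benzyloxy)-6-methoxy-2-(4-methoxyphenyl)-2,3-dihydro-1-benzofuran-3-carboxylic acid | O(Cc1ccccc1)c1cc(OC)cc2c1[C@H](C(=O)O)[C@@H](c1ccc(OC)cc1)O2 | intermediate
6 | 1,3-dioxoisoindolin-2-yl (2S,3S)-4-(benzyloxy)-6-methoxy-2-(4-methoxyphenyl)-2,3-dihydro-1-benzofuran-3-carboxylate | O(Cc1ccccc1)c1cc(OC)cc2c1[C@H](C(=O)ON1C(=O)c3ccccc3C1=O)[C@@H](c1ccc(OC)cc1)O2 | intermediate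
7 | 4-bromo-2-methoxyphenol | COc1cc(Br)ccc1O | starting material
8 | (4-bromo-2-methoxyphenoxy)triisopropylsilane | COc1cc(Br)ccc1O[Si](C(C)C)(C(C)C)C(C)C | intermediate
9 | [3-methoxy-4-(triisopropylsilyloxy)phenyl]zinc chloride (lithium chloride adduct, not isolated) | COc1cc([Zn]Cl)ccc1O[Si](C(C)C)(C(C)C)C(C)C | intermediate
10 | (2S,3S)-4-(benzyloxy)-6-methoxy-3-[3-methoxy-4-(triisopropylsilyloxy)phenyl]-2-(4-methoxyphenyl)-2,3-dihydro-1-benzofuran | O(Cc1ccccc1)c1cc(OC)cc2c1[C@H](c1ccc(O[Si](C(C)C)(C(C)C)C(C)C)c(OC)c1)[C@@H](c1ccc(OC)cc1)O2 | intermediate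
11 | (2S,3S)-6-methoxy-3-[3-methoxy-4-(triisopropylsilyloxy)phenyl]-2-(4-methoxyphenyl)-2,3-dihydro-1-benzofuran-4-ol | Oc1cc(OC)cc2c1[C@H](c1ccc(O[Si](C(C)C)(C(C)C)C(C)C)c(OC)c1)[C@@H](c1ccc(OC)cc1)O2 | intermediate
12 | (2S,3S)-6-methoxy-3-[3-methoxy-4-(triisopropylsilyloxy)phenyl]-2-(4-methoxyphenyl)-2,3-dihydro-1-benzofuran-4-yl trifluoromethanesulfonate | O(S(=O)(=O)C(F)(F)F)c1cc(OC)cc2c1[C@H](c1ccc(O[Si](C(C)C)(C(C)C)C(C)C)c(OC)c1)[C@@H](c1ccc(OC)cc1)O2 | intermediate
13 | 1-ethynyl-4-methoxybenzene (4-ethynylanisole) | C#Cc1ccc(OC)cc1 | starting material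
14 | triisopropyl{2-methoxy-4-[(2S,3S)-6-methoxy-2-(4-methoxyphenyl)-4-[(4-methoxyphenyl)ethynyl]-2,3-dihydro-1-benzofuran-3-yl]phenoxy}silane | COc1ccc(C#Cc2cc(OC)cc3c2[C@H](c2ccc(O[Si](C(C)C)(C(C)C)C(C)C)c(OC)c2)[C@@H](c2ccc(OC)cc2)O3)cc1 | intermediate
15 | 2-methoxy-4-[(2S,3S)-6-methoxy-2-(4-methoxyphenyl)-4-[(4-methoxyphenyl)ethynyl]-2,3-dihydro-1-benzofuran-3-yl]phenol | COc1ccc(C#Cc2cc(OC)cc3c2[C@H](c2ccc(O)c(OC)c2)[C@@H](c2ccc(OC)cc2)O3)cc1 | intermediate
16 | pterostilbene, 4-[(E)-2-(3,5-dimethoxyphenyl)ethenyl]phenol | COc1cc(/C=C/c2ccc(O)cc2)cc(OC)c1 | starting material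
17 | 4-[(2R)-2-(3,5-dimethoxyphenyl)-2-{2-hydroxy-3-methoxy-5-[(2S,3S)-6-methoxy-2-(4-methoxyphenyl)-4-[(4-methoxyphenyl)ethynyl]-2,3-dihydro-1-benzofuran-3-yl]phenyl}ethylidene]cyclohexa-2,5-dien-1-one (quinone methide, not isolated) | COc1ccc(C#Cc2cc(OC)cc3c2[C@H](c2cc(OC)c(O)c(c2)[C@@H](c2cc(OC)cc(OC)c2)C=C2C=CC(=O)C=C2)[C@@H](c2ccc(OC)cc2)O3)cc1 | intermediate
18 | 4-[(2R,3R)-3-(3,5-dimethoxyphenyl)-7-methoxy-5-[(2S,3S)-6-methoxy-2-(4-methoxyphenyl)-4-[(4-methoxyphenyl)ethynyl]-2,3-dihydro-1-benzofuran-3-yl]-2,3-dihydro-1-benzofuran-2-yl]phenol | COc1ccc(C#Cc2cc(OC)cc3c2[C@H](c2cc(OC)c4c(c2)[C@@H](c2cc(OC)cc(OC)c2)[C@H](c2ccc(O)cc2)O4)[C@@H](c2ccc(OC)cc2)O3)cc1 | intermediate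
19 | (2S,3S)-3-[(2R,3R)-3-(3,5-dihydroxyphenyl)-7-hydroxy-2-(4-hydroxyphenyl)-2,3-dihydro-1-benzofuran-5-yl]-2-(4-hydroxyphenyl)-4-[(4-hydroxyphenyl)ethynyl]-2,3-dihydro-1-benzofuran-6-ol | Oc1ccc(C#Cc2cc(O)cc3c2[C@H](c2cc(O)c4c(c2)[C@@H](c2cc(O)cc(O)c2)[C@H](c2ccc(O)cc2)O4)[C@@H](c2ccc(O)cc2)O3)cc1 | intermediate
20 | (2S,3S)-3-[(2R,3R)-3-(3,5-dihydroxyphenyl)-7-hydroxy-2-(4-hydroxyphenyl)-2,3-dihydro-1-benzofuran-5-yl]-2-(4-hydroxyphenyl)-4-[(Z)-2-(4-hydroxyphenyl)ethenyl]-2,3-dihydro-1-benzofuran-6-ol | Oc1ccc(/C=C\c2cc(O)cc3c2[C@H](c2cc(O)c4c(c2)[C@@H](c2cc(O)cc(O)c2)[C@H](c2ccc(O)cc2)O4)[C@@H](c2ccc(O)cc2)O3)cc1 | target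

## Step count and least certain steps

Total: 14 steps. Longest linear sequence: 13 steps (1 to 20 through steps 1–5 and 7–14); step 6 is the only step off the main line.

**Step 12 (key step).** Three processes can undercut it. Homo-coupling of the stilbene radical may outrun cross-coupling, because 16 is oxidised at least as readily as 15. Oxidation of 15 may continue at the doubly benzylic C3 hydrogen para to the phenol, giving a quinone methide that aromatises the first dihydrofuran and destroys C3. And the lack of facial control at C3′ costs about half of whatever cross-product forms. The fallback reverses the order of union; it sets out from 7, 16 and 6 and returns at 18. Bromophenol 7 is cheap, can be used in large excess, has its para position blocked by bromine and has no benzylic hydrogen. It is coupled with 16 under Ag2O to the racemic trans bromophenylcoumaran F1. Silylation with TIPSCl and preparative HPLC on a chiral phase give the (2R,3R) silyl ether F2. Bromine–lithium exchange and ZnCl2 give arylzinc chloride F3, which is joined to redox-active ester 6 under the conditions of step 7 to give benzyl ether F4, with C3 again set trans by C2. Hydrogenolysis to phenol F5, triflation to triflate F6, Sonogashira coupling with 13 to alkyne silyl ether F7 and desilylation with fluoride lead back to 18. The resolution is thus moved to a cheap early racemate, and no diastereomer is discarded late.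

**Step 7.** The C3 radical is hindered (flanked by the C2 aryl group and the C4 benzyloxy group) and doubly stabilised, so it may escape capture by nickel and instead dimerise, abstract hydrogen, or lose the C2 hydrogen to give a benzofuran; partial cis arylation is also possible. The fallback reverses the polarity of the union; it sets out from acid 5 and aryl bromide 8 and returns at 10, with no new compound. Acid 5 is oxidised directly as its caesium carboxylate by a photoexcited iridium catalyst (Ir[dF(CF3)ppy]2(dtbbpy)PF6, blue light), and the C3 radical is intercepted by the nickel catalyst (NiCl2(dme), 4,4′-di-tert-butyl-2,2′-bipyridine) that has added to the C–Br bond of 8 (Cs2CO3, DMF). Neither ester 6 nor zinc reagent 9 is then needed.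

**Step 3 (with step 2 before it).** The most likely fault is loss of configurational purity at C2. In the acidic orthoformate medium the C2–O1 bond is a cyclic 4-methoxybenzyl aryl ether and can ionise and re-close, and in step 2 any enolisation opens the ring to the chalcone. A shift of the C2 aryl group in place of ring-A carbon C4a would lower the yield but not the purity. The fallback replaces reliance on chiral-pool fidelity by a classical resolution; it sets out from 5 and returns at 5. Partly racemised acid 5 is crystallised as its 1-phenylethylammonium salt F8 (with the amine enantiomer for which the (2S,3S) acid gives the less soluble salt), and acidification returns 5 of upgraded purity. Because C3 is slaved to C2, only enantiomers, not diastereomers, have to be parted.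

**Step 14.** Over-reduction to the saturated diarylethane and Z-to-E isomerisation on palladium are the likely faults, made worse by a polar heptaphenol that adsorbs strongly on the catalyst and is hard to separate from close analogues. The fallback replaces catalytic hydrogenation by a stoichiometric syn-hydrometalation; it sets out from 19 and returns at 20. Acetylation (Ac2O, pyridine) gives alkyne heptaacetate F9. Hydroboration with dicyclohexylborane and protonolysis of the alkenylborane with acetic acid, both stereoretentive, give Z-alkene heptaacetate F10, which cannot be reduced further by this reagent. Methanolysis (K2CO3, degassed MeOH) returns 20.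

## Further compounds

F1 | step 12 | racemic trans-4-[5-bromo-3-(3,5-dimethoxyphenyl)-7-methoxy-2,3-dihydro-1-benzofuran-2-yl]phenol (racemate; the 2R,3R enantiomer is drawn) | Brc1cc(OC)c2c(c1)[C@@H](c1cc(OC)cc(OC)c1)[C@H](c1ccc(O)cc1)O2
F2 | step 12 | {4-[(2R,3R)-5-bromo-3-(3,5-dimethoxyphenyl)-7-methoxy-2,3-dihydro-1-benzofuran-2-yl]phenoxy}triisopropylsilane | Brc1cc(OC)c2c(c1)[C@@H](c1cc(OC)cc(OC)c1)[C@H](c1ccc(O[Si](C(C)C)(C(C)C)C(C)C)cc1)O2
F3 | step 12 | {(2R,3R)-3-(3,5-dimethoxyphenyl)-7-methoxy-2-[4-(triisopropylsilyloxy)phenyl]-2,3-dihydro-1-benzofuran-5-yl}zinc chloride | Cl[Zn]c1cc(OC)c2c(c1)[C@@H](c1cc(OC)cc(OC)c1)[C@H](c1ccc(O[Si](C(C)C)(C(C)C)C(C)C)cc1)O2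
F4 | step 12 | (2S,3S)-4-(benzyloxy)-3-{(2R,3R)-3-(3,5-dimethoxyphenyl)-7-methoxy-2-[4-(triisopropylsilyloxy)phenyl]-2,3-dihydro-1-benzofuran-5-yl}-6-methoxy-2-(4-methoxyphenyl)-2,3-dihydro-1-benzofuran | O(Cc1ccccc1)c1cc(OC)cc2c1[C@H](c1cc(OC)c3c(c1)[C@@H](c1cc(OC)cc(OC)c1)[C@H](c1ccc(O[Si](C(C)C)(C(C)C)C(C)C)cc1)O3)[C@@H](c1ccc(OC)cc1)O2
F5 | step 12 | (2S,3S)-3-{(2R,3R)-3-(3,5-dimethoxyphenyl)-7-methoxy-2-[4-(triisopropylsilyloxy)phenyl]-2,3-dihydro-1-benzofuran-5-yl}-6-methoxy-2-(4-methoxyphenyl)-2,3-dihydro-1-benzofuran-4-ol | Oc1cc(OC)cc2c1[C@H](c1cc(OC)c3c(c1)[C@@H](c1cc(OC)cc(OC)c1)[C@H](c1ccc(O[Si](C(C)C)(C(C)C)C(C)C)cc1)O3)[C@@H](c1ccc(OC)cc1)O2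
F6 | step 12 | (2S,3S)-3-{(2R,3R)-3-(3,5-dimethoxyphenyl)-7-methoxy-2-[4-(triisopropylsilyloxy)phenyl]-2,3-dihydro-1-benzofuran-5-yl}-6-methoxy-2-(4-methoxyphenyl)-2,3-dihydro-1-benzofuran-4-yl trifluoromethanesulfonate | O(S(=O)(=O)C(F)(F)F)c1cc(OC)cc2c1[C@H](c1cc(OC)c3c(c1)[C@@H](c1cc(OC)cc(OC)c1)[C@H](c1ccc(O[Si](C(C)C)(C(C)C)C(C)C)cc1)O3)[C@@H](c1ccc(OC)cc1)O2
F7 | step 12 | triisopropylsilyl ether of 18 at the C2′ aryl oxygen | COc1ccc(C#Cc2cc(OC)cc3c2[C@H](c2cc(OC)c4c(c2)[C@@H](c2cc(OC)cc(OC)c2)[C@H](c2ccc(O[Si](C(C)C)(C(C)C)C(C)C)cc2)O4)[C@@H](c2ccc(OC)cc2)O3)cc1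
F0 | step 7 | none | none
F8 | step 3 | 1-phenylethylammonium (2S,3S)-4-(benzyloxy)-6-methoxy-2-(4-methoxyphenyl)-2,3-dihydro-1-benzofuran-3-carboxylate (one enantiomer of the amine, drawn without its configuration) | O(Cc1ccccc1)c1cc(OC)cc2c1[C@H](C(=O)[O-])[C@@H](c1ccc(OC)cc1)O2.CC([NH3+])c1ccccc1
F9 | step 14 | heptaacetate of alkyne 19 | CC(=O)Oc1ccc(C#Cc2cc(OC(C)=O)cc3c2[C@H](c2cc(OC(C)=O)c4c(c2)[C@@H](c2cc(OC(C)=O)cc(OC(C)=O)c2)[C@H](c2ccc(OC(C)=O)cc2)O4)[C@@H](c2ccc(OC(C)=O)cc2)O3)cc1
F10 | step 14 | heptaacetate of target 20 (Z-alkene) | CC(=O)Oc1ccc(/C=C\c2cc(OC(C)=O)cc3c2[C@H](c2cc(OC(C)=O)c4c(c2)[C@@H](c2cc(OC(C)=O)cc(OC(C)=O)c2)[C@H](c2ccc(OC(C)=O)cc2)O4)[C@@H](c2ccc(OC(C)=O)cc2)O3)cc1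
A1 | alternative 1 | anti 1,1,2-triarylethyl B(mac) boronate, C3 as in the target and boron on C2 | COCOc1cc(OC)cc(Cl)c1[C@H](c1cc(OC)c2c(c1)[C@@H](c1cc(OC)cc(OC)c1)[C@H](c1ccc(OC)cc1)O2)[C@H](c1ccc(OC)cc1)B1OC2(C)c3cccc4cccc(c34)C2(C)O1
A2 | alternative 1 | B(mac) boronate of (E)-2-[2-chloro-4-methoxy-6-(methoxymethoxy)phenyl]ethenylboronic acid | COCOc1cc(OC)cc(Cl)c1/C=C/B1OC2(C)c3cccc4cccc(c34)C2(C)O1
A3 | alternative 1 | (2R,3R)-5-bromo-3-(3,5-dimethoxyphenyl)-7-methoxy-2-(4-methoxyphenyl)-2,3-dihydro-1-benzofuran | Brc1cc(OC)c2c(c1)[C@@H](c1cc(OC)cc(OC)c1)[C@H](c1ccc(OC)cc1)O2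
A4 | alternative 1 | 4-methoxyphenyllithium | [Li]c1ccc(OC)cc1
A5 | alternative 2 | methyl (2S,3S)-4-(benzyloxy)-6-methoxy-2-(4-methoxyphenyl)-2,3-dihydro-1-benzofuran-3-carboxylate (identical with 4) | O(Cc1ccccc1)c1cc(OC)cc2c1[C@H](C(=O)OC)[C@@H](c1ccc(OC)cc1)O2
A6 | alternative 3 | methyl (2S,3S)-3-(3-bromo-5-methoxy-4-pivaloyloxyphenyl)-5-hydroxy-6-methoxy-2-(4-methoxyphenyl)-2,3-dihydro-1-benzofuran-4-carboxylate | COC(=O)c1c(O)c(OC)cc2c1[C@H](c1cc(Br)c(OC(=O)C(C)(C)C)c(OC)c1)[C@@H](c1ccc(OC)cc1)O2
A7 | alternative 3 | methyl 5-methoxy-3,6-dioxocyclohexa-1,4-diene-1-carboxylate | COC(=O)C1=CC(=O)C=C(OC)C1=O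
A8 | alternative 3 | 2-bromo-6-methoxy-4-[(E)-2-(4-methoxyphenyl)ethenyl]phenyl 2,2-dimethylpropanoate | COc1ccc(/C=C/c2cc(Br)c(OC(=O)C(C)(C)C)c(OC)c2)cc1
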